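The earlier runs and the new flask stem from a simulated flask with constants of no real substance, noise included.

The amber run held 12% of target at 1.33 min and the colder blue run 5% at 4.00 min, and I had to decide whether the next flask should be charged warm, as theta, or cold, as alpha.

| flask | starting material | protic impurity | temperature | remark | time |
|---|---|---|---|---|---|
| blue | 0.050 M | 0.025 M | −10 °C | run made earlier |  |
| amber | 0.050 M | 0.10 M | 8 °C | run made earlier |  |
| theta | 0.050 M | 0.0500 M | 20 °C |  | 5.0 min |
| alpha | 0.050 M | 0.0500 M | −5 °C |  | 5.0 min |

| run | time / min | target / % |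
|---|---|---|
| blue | 1.00 | 2 |
| blue | 2.00 | 2 |
| blue | 4.00 | 5 |
| blue | 6.00 | 8 |
| blue | 12.0 | 7 |
| amber | 1.33 | 12 |
| amber | 2.50 | 16 |
| amber | 4.00 | 18 |
| amber | 5.00 | 16 |

(scatter of a reading: 1.5 percentage points)

- which flask leads in amount of target, in percent of the starting material charged ("all alike" within 1.5 percentage points) (theta / alpha / all alike)
- how much target is there at the end, in percent of the starting material charged: theta
- how much target is there at the end, in percent of the starting material charged: alpha

- in a conversion other conformer counts as not yet reacted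

The late readings of both runs flattened, though their dips lie within the scatter, so I counted turnovers. From those two readings I took the early speed (the initial rate) as a fraction of the charge per minute:

amber 0.0902 min⁻¹, blue 0.0125 min⁻¹, ratio 7.22

The runs also differ in protic impurity, but I laid this whole ratio on temperature and spread it evenly per degree in the logarithm. The turnover count is the early speed at a flask's temperature multiplied by its time, the share of a charge that this speed would make:

theta 168%, alpha 10.8%

The highest readings, 8% in blue and 18% in amber, spread the same way, gave ceilings: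

theta 30.9%, alpha 10.0%

I took the smaller of count and ceiling. Alpha's count came out about equal to its ceiling, so I expected about 10.0%. Theta's count stood far above its ceiling, so I expected about 30.9%. I chose to charge warm.

The forecast gave 7% for theta and 11% for alpha: “Alpha probably leads”.

The flasks gave 24.6% in theta and 10.2% in alpha, so theta led.

    starting material ⇌ other conformer (K = 1.30, k = 0.0440 s⁻¹, Ea = 70.0 kJ mol⁻¹, ΔH = −11.0 kJ mol⁻¹)
    starting material → target (k = 0.0130 s⁻¹, Ea = 81.0 kJ mol⁻¹)
    other conformer → isomer of the product A (k = 0.00720 s⁻¹, Ea = 86.0 kJ mol⁻¹)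
    target ⇌ isomer of the product A (K = 5.60, k = 0.00380 s⁻¹, Ea = 82.0 kJ mol⁻¹, ΔH = −58.0 kJ mol⁻¹)
    target ⇌ isomer of the product B (K = 0.290, k = 0.00240 s⁻¹, Ea = 81.0 kJ mol⁻¹, ΔH = −26.0 kJ mol⁻¹)
    other conformer ⇌ dormant form (K = 0.320, k = 0.0760 s⁻¹, Ea = 72.0 kJ mol⁻¹, ΔH = −59.0 kJ mol⁻¹)
    starting material + protic impurity → quenched substrate (k = 0.0470 M⁻¹ s⁻¹, Ea = 44.0 kJ mol⁻¹)
    (constants at 20 °C)

Theta held 28.0% of target at 2.50 min and 24.6% at 5.00 min, while alpha ended near its count of 10.8%. The neighbour flask, like alpha but kept at −30 °C, has a count of 0.695%, which is below its ceiling of 3.25%. That neighbour flask held 94.5% of starting material and 0.408% of target.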